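**The question.** How much X stands in the midnight flask at the asked time, and what order in E does the summer charge show at the outset?

| flask | Z | J | E | X | time |
|---|---|---|---|---|---|
| summer | 0.400 M | 0.400 M | 0.0200 M |  |  |
| dawn | 0.240 M | 0.240 M | 0.0200 M |  |  |
| autumn | 0.400 M | 0.400 M | 0.0100 M |  |  |
| winter | 0.400 M | 0.400 M | 0.0200 M | 0.200 M |  |
| midnight | 0.400 M | 0.200 M | 0.0600 M |  | 80 min |

| run | time / min | [X] / M |
|---|---|---|
| summer run | 10 | 0.0305 |
| summer run | 20 | 0.0616 |
| summer run | 30 | 0.0846 |
| summer run | 40 | 0.1007 |
| summer run | 50 | 0.1159 |
| summer run | 60 | 0.1261 |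
| summer run | 70 | 0.1302 |
| summer run | 80 | 0.1362 |
| dawn run | 10 | 0.0199 |
| dawn run | 20 | 0.0404 |
| dawn run | 30 | 0.0554 |
| dawn run | 40 | 0.0690 |
| dawn run | 50 | 0.0765 |
| dawn run | 60 | 0.0820 |
| dawn run | 70 | 0.0834 |
| dawn run | 80 | 0.0866 |
| autumn run | 10 | 0.0209 |
| autumn run | 20 | 0.0383 |
| autumn run | 30 | 0.0530 |
| autumn run | 40 | 0.0661 |
| autumn run | 50 | 0.0732 |
| autumn run | 60 | 0.0812 |
| autumn run | 70 | 0.0877 |
| autumn run | 80 | 0.0898 |
| winter run | 10 | 0.2063 |
| winter run | 20 | 0.2139 |
| winter run | 30 | 0.2183 |
| winter run | 40 | 0.2201 |
| winter run | 50 | 0.2190 |
| winter run | 60 | 0.2153 |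
| winter run | 70 | 0.2091 |
| winter run | 80 | 0.2049 |

(standard deviation of a reading: 0.001 M)

* reaction order in [E] at the outset, round the charge of the summer run, defined at two percent of the Z turned into X
* X in the midnight run at 80 min, as a share of the Z charged

- Overall: Z + J -> X, with E as catalyst.
- Constant volume, constant temperature.
- The analysis sees a species whether free or bound.
- "The second partner" is J.
- An order is taken over about fifteen percent of the charge, up and down.

**The order.** With half the E of summer, the autumn run had made 0.622 of the summer X at 20 min, as read. That gave me an order of 0.686, a reading over a wider step than the one asked.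

**First way.** I chose one quantity, the loss constant of X: the fraction of the standing X that disappears per minute. Winter and summer differ in their charge by the added X. So if X took no part in its own making, their difference would decay as a pure exponential, whatever the formation did. The difference fell from 0.200 M to 0.06870 M at 80 min, which gave 0.0134 min⁻¹.

**Second way.** Winter's highest reading, 0.2201 M at 40 min, stood above its neighbours, so there formation just balanced loss. Summer was still climbing at that time, by 0.00157 M min⁻¹. Equal formation in both flasks then made that slope the loss constant times the difference of their readings, which gave 0.0131 min⁻¹. These are other readings, a local slope against a long logarithm, and the two agreed, so I trusted the first. It means a lifetime of 74.9 min, which is of the order of the run itself.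

**Midnight.** In the midnight flask J is the limiting reagent, 0.200 M against 0.400 M of Z, so the ceiling was 50.0 % of the Z charged. I took J as falling first-order, starting from the mean summer rate over the first 20 min, per J, and scaling it by my order for the E charge. That gave 0.0164 min⁻¹. Making at that constant and losing at the loss constant integrate in closed form to a difference of two exponentials, and at 80 min this came to 20.0 % of Z.

**The forecast.** It gave an order of 0.55 (0.42 to 0.7) and 33 % (25 % to 42 %), reading winter as “strong inhibition by X, plus a slow later loss of X”. My reckoning differs from it on both numbers.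

**The flask.** The order came out at 0.65 and the midnight X at 23.5 % of Z, which is 0.0940 M.

    E + Z → EZ (3.282 M⁻¹ min⁻¹)
    EZ + J → Jy (1.230 M⁻¹ min⁻¹)
    Jy → X + E (0.2916 min⁻¹)
    X → Yx (0.01344 min⁻¹)
    Z + J → X (0.005292 M⁻¹ min⁻¹)

In the midnight flask the direct step Z + J → X made no difference to that share. Against the J charged, the X standing at 80 min is 47.0 %, and at the loss constant 0.0134 min⁻¹ that is the share surviving an age of 56.5 min. Taken as one batch from the whole J charge, the midnight X was made at about 23.5 min.

Readings and results are calculated with constants of no real substance, and the scatter is random.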